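**Retrosynthetic overview**

1. The two angelates go on last, onto a 7,15-diol whose C1 oxygen is still a silyl ether; C1 oxidation and migration of an exocyclic C3=C12 bond then give the enone. The C7 carbinol comes from a hydroxyl-directed anti reduction of a 15-hydroxy-7-ketone.
2. Key disconnection C15–C6: ligand-controlled Mukaiyama hydroxymethylation of the tricyclic C6=C7 enol silane with formaldehyde. Enabling feature: in the seven-membered ring C5–C6–C7–C8–C9–C10–C11 the oxygenated C7 sits next to C6, so O–C15–C6–C7–O is an aldol retron and C6=C7 is a Bredt-allowed enol ether (C5=C6 is not). With C1 kept as an ether, no carbonyl can open the cyclobutane bonds C5–C11 or C5–C4 from C6.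
3. Seven-membered ring: intramolecular aldol of a chain ethyl ketone (C6 enolate) onto the cyclobutanone carbon C5, then radical removal of the C5 oxygen.
4. Six-membered ring and cyclobutane in one step: intramolecular vinylketene–alkene [2+2] of an open-chain acid, its facial course relayed from a C1 silyloxy stereocentre made by a catalytic vinylogous Mukaiyama aldol.
5. Chain from geranyl acetate and methyl 3-methylbut-2-enoate. Ring order: four- and six-membered together, then seven-membered.

Key step: step 13

Remark: ring compounds carry longipinane locants, and the open-chain precursors use the same ones. C1 is the oxygenated carbon of the three-carbon bridge, then C2 and C3 (C3 bears C12). C4 and C11 are the bridgeheads. C5 and C10 are the one-carbon bridges (C10 bears methyl C13). C6–C9 form the four-carbon bridge (C6 bears methyl C14 and C15). The target is taken exactly as the SMILES defines it.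

**Route**

Step 1
Reactants: 1 geranyl acetate
Product: 2 6,7-epoxygeranyl acetate (racemic epoxide)
Conditions: mCPBA, NaHCO3, CH2Cl2, 0 °C
Reagents that add atoms: mCPBA, OOC(=O)c1cccc(Cl)c1
Why: Prilezhaev epoxidation takes the electron-rich 6,7-alkene before the 2,3-alkene, which the allylic acetate deactivates; the epoxide stereocentre is destroyed in step 2.

Step 2
Reactants: 2 6,7-epoxygeranyl acetate
Product: 4 (2E)-3-methyl-6-oxohex-2-en-1-yl acetate, via glycol 3 (not isolated)
Conditions: H5IO6, THF/H2O, 0 °C to rt
Reagents that add atoms: water, O (tertiary hydroxyl of 3 only)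
Why: acid-mediated epoxide hydrolysis followed by Malaprade glycol cleavage removes the terminal C3 unit as acetone and leaves the C7 aldehyde, with the E alkene untouched.

Step 3
Reactants: 4 (2E)-3-methyl-6-oxohex-2-en-1-yl acetate
Product: 5 (2E)-3-methyloct-2-ene-1,6-diol (racemic at the secondary carbinol)
Conditions: EtMgBr (3.3 equiv), THF, −78 to 0 °C; aq. NH4Cl
Reagents that add atoms: ethylmagnesium bromide, CC[Mg]Br
Why: Grignard addition to the aldehyde brings in C6 and C14, and the excess reagent removes the acetate by double addition, so both alcohols are free for one oxidation.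

Step 4
Reactants: 5 (2E)-3-methyloct-2-ene-1,6-diol
Product: 6 (2E)-3-methyl-6-oxooct-2-enal
Conditions: Dess–Martin periodinane (2.4 equiv), NaHCO3, CH2Cl2, 0 °C to rt
Reagents that add atoms: none
Why: Dess–Martin oxidation converts the allylic primary alcohol to the E enal and the secondary alcohol to the ethyl ketone under neutral conditions that should not isomerise the alkene.

Step 5
Reactants: 7 methyl 3-methylbut-2-enoate
Product: 9 tert-butyl[(1-methoxy-3-methylbuta-1,3-dien-1-yl)oxy]dimethylsilane, via lithium dienolate 8 (not isolated)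
Conditions: LDA, THF/DMPU, −78 °C; TBSCl
Reagents that add atoms: tert-butyldimethylsilyl chloride, CC(C)(C)[Si](C)(C)Cl; lithium diisopropylamide, CC(C)N([Li])C(C)C (lithium of 8 only)
Why: γ-deprotonation of the senecioate and O-silylation give the silyl dienol ether, the nucleophile for the vinylogous aldol.

Step 6
Reactants: 6 (2E)-3-methyl-6-oxooct-2-enal; 9 silyl dienol ether
Product: 11 methyl (2E,5S,6E)-5-hydroxy-3,7-dimethyl-10-oxododeca-2,6-dienoate, via trichlorosilyl ether 10 (not isolated)
Conditions: SiCl4, binaphthyldiamine-derived bisphosphoramide (5 mol %, the enantiomer that gives 5S), i-Pr2NEt (cat.), CH2Cl2, −78 °C; aq. NaHCO3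
Reagents that add atoms: silicon tetrachloride, Cl[Si](Cl)(Cl)Cl (trichlorosilyl group of 10 only)
Why: catalytic enantioselective vinylogous Mukaiyama aldol (Lewis-base-activated SiCl4) adds the dienolate through its γ-carbon to the aldehyde only (the ketone is inert), forms the C1–C2 bond and the E enoate, and sets the C1 carbinol by catalyst control.

Step 7
Reactants: 11 δ-hydroxy enoate
Product: 12 methyl (2E,5S,6E)-5-[(tert-butyldimethylsilyl)oxy]-3,7-dimethyl-10-oxododeca-2,6-dienoate
Conditions: TBSCl, imidazole, DMF, rt
Reagents that add atoms: tert-butyldimethylsilyl chloride, CC(C)(C)[Si](C)(C)Cl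
Why: silylation protects the C1 carbinol, which must stay an ether until the end and acts as the steric control element in step 9.

Step 8
Reactants: 12 silyl ether ester
Product: 13 (2E,5S,6E)-5-[(tert-butyldimethylsilyl)oxy]-3,7-dimethyl-10-oxododeca-2,6-dienoic acid
Conditions: LiOH, THF/MeOH/H2O, rt; dilute HCl to pH 4
Reagents that add atoms: lithium hydroxide, [Li+].[OH-]
Why: saponification of the methyl ester gives the acid; the secondary TBS ether and the ketone tolerate aqueous hydroxide at room temperature.

Step 9
Reactants: 13 dienoic acid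
Product: 16 4-[(tert-butyldimethylsilyl)oxy]-7-methyl-2-methylidene-7-(3-oxopentyl)bicyclo[3.1.1]heptan-6-one (silyloxy syn to the carbonyl bridge; 3-oxopentyl chain anti to the three-carbon bridge), via acid chloride 14 (not isolated), via vinylketene 15 (not isolated)
Conditions: 1-chloro-N,N,2-trimethylprop-1-en-1-amine, CH2Cl2, 0 °C to rt; then slow addition to Et3N, toluene, 110 °C, high dilution
Reagents that add atoms: 1-chloro-N,N,2-trimethylprop-1-en-1-amine, CC(C)=C(Cl)N(C)C (chlorine of 14 only)
Why: the acid chloride loses HCl by 1,4-elimination of the γ-methyl hydrogen cis to the acyl group to give vinylketene 15, which undergoes the intramolecular crossed [2+2] ketene–alkene cycloaddition (C5 to the less substituted C11, C4 to the cation-stabilising C10) and closes the six-membered ring and the cyclobutanone together; the E alkene puts the C10 methyl on the side of the three-carbon bridge and the chain on the other face, and the C1 stereocentre selects the alkene face through allylic 1,3-strain (H next to the C10 methyl, OTBS turned away from the C10 bridge), which sets C4, C10 and C11.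

Step 10
Reactants: 16 bicyclic diketone
Product: 18 methyl oxalate of 1-[(tert-butyldimethylsilyl)oxy]-5-hydroxy-15-norlongipin-3(12)-en-7-one (both C6 epimers), via lithium aldolate 17 (not isolated)
Conditions: LiHMDS, THF, −78 to −20 °C; then ClC(O)CO2Me, −78 to 0 °C
Reagents that add atoms: methyl chlorooxoacetate, COC(=O)C(Cl)=O; lithium hexamethyldisilazide, C[Si](C)(C)N([Li])[Si](C)(C)C (lithium of 17 only)
Why: intramolecular aldol addition in which only the C6 enolate can reach the strained, non-enolisable cyclobutanone C5 (seven-membered closure from the lower face, which fixes C5), while the C8 enolate would have to form a bicyclo[2.1.1]hexane and returns by proton transfer; the tertiary aldolate is acylated before retro-aldol can occur, and the C6 epimers are levelled in step 12.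

Step 11
Reactants: 18 tertiary methyl oxalate
Product: 19 1-[(tert-butyldimethylsilyl)oxy]-15-norlongipin-3(12)-en-7-one (both C6 epimers)
Conditions: Bu3SnH, AIBN (cat.), toluene, 110 °C
Reagents that add atoms: none
Why: Barton–McCombie-type radical deoxygenation of a tertiary methyl oxalate gives the C5 cyclobutyl radical, which can take hydrogen only on its open exo face, so C5–H has the configuration the cage dictates.

Step 12
Reactants: 19 tricyclic ketone
Product: 20 1-[(tert-butyldimethylsilyl)oxy]-7-[(trimethylsilyl)oxy]-15-norlongipina-3(12),6-diene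
Conditions: TMSCl, NaI, Et3N, MeCN, rt
Reagents that add atoms: chlorotrimethylsilane, C[Si](C)(C)Cl
Why: thermodynamic silyl enol ether formation with iodotrimethylsilane made in situ leads to the more substituted C6=C7 enol ether, which removes the C6 epimer mixture and fixes the site of the next step.

Step 13
Reactants: 20 tricyclic enol silane
Product: 21 1-[(tert-butyldimethylsilyl)oxy]-15-hydroxylongipin-3(12)-en-7-one (C15 on the face of C6 next to C4, C14 next to C11)
Conditions: Sc(OTf)3 (10 mol %), 6,6'-bis(1-hydroxy-2,2-dimethylpropyl)-2,2'-bipyridine (12 mol %, enantiomer chosen for attack on the C6 face next to C4), aq. HCHO (5 equiv), DME/H2O, −20 °C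
Reagents that add atoms: formaldehyde, C=O
Why: Mukaiyama aldol addition in which the chiral Sc(III)–bipyridine-diol complex binds formaldehyde in the aqueous medium, the tetrasubstituted C6=C7 enol silane attacks it through an open transition state and the silyl group ends on water, so the C15–C6 bond and the quaternary stereocentre C6 form in one event. The closest known reaction type is the scandium/chiral-bipyridine-catalysed hydroxymethylation of silicon enolates with aqueous formaldehyde, which also builds quaternary α-carbons from α,α-disubstituted enolates. No ring is closed. The configuration at C6 is controlled by the ligand, because the tricycle has a local mirror plane through C5–C6–C7–C8–C9–C10 and the two faces of the enol ether differ only in the distant C1(OTBS) and C3(=CH2) ends of the three-carbon bridge; the C1 silyloxy group leans over the C11 face and should add a matched bias for attack next to C4. The step needs site selectivity (C6 only, secured by the regiodefined enol silane of step 12; the exocyclic alkene is not nucleophilic enough), facial selectivity (ligand) and survival of the cyclobutane, which is safe because C1 is still an ether and no free enolate, cation or radical arises at C6. The β-ketol has no hydrogen on C6 and cannot epimerise.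

Step 14
Reactants: 21 β-ketol
Product: 22 1-[(tert-butyldimethylsilyl)oxy]longipin-3(12)-ene-7,15-diol (C7 hydroxyl trans to C15, cis to C14)
Conditions: Me4NBH(OAc)3, MeCN/AcOH, −30 to 0 °C
Reagents that add atoms: none
Why: Evans–Saksena hydroxyl-directed reduction: the C15 hydroxyl binds boron and delivers hydride to the C7 carbonyl on the face that carries C15, so the new hydroxyl is trans to C15 and cis to the C6 methyl.

Step 15
Reactants: 22 diol
Product: 23 1-[(tert-butyldimethylsilyl)oxy]longipin-3(12)-ene-7,15-diyl bis[(2Z)-2-methylbut-2-enoate]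
Conditions: LiHMDS (2.2 equiv), THF, −78 °C; angelic anhydride (3 equiv), −78 to 0 °C; aq. NH4Cl
Reagents that add atoms: angelic anhydride, C/C=C(/C)C(=O)OC(=O)/C(C)=C\C
Why: acylation of the lithium dialkoxide with the anhydride at low temperature esterifies both hindered neopentyl-type hydroxyls without acid or nucleophilic catalyst, conditions under which angelates keep their Z geometry.

Step 16
Reactants: 23 bis-angelate silyl ether
Product: 24 1-hydroxylongipin-3(12)-ene-7,15-diyl bis[(2Z)-2-methylbut-2-enoate]
Conditions: HF·pyridine, pyridine/THF, 0 °C to rt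
Reagents that add atoms: none
Why: fluoride-mediated desilylation under buffered conditions frees the C1 carbinol and leaves the angelates and the 1,1-disubstituted alkene untouched.

Step 17
Reactants: 24 C1 alcohol
Product: 26 CNP0240716.1, via β,γ-enone 25 (not isolated)
Conditions: Dess–Martin periodinane, NaHCO3, CH2Cl2, 0 °C; then DBU (0.1 equiv), 0 °C
Reagents that add atoms: none
Why: Dess–Martin oxidation gives the β,γ-unsaturated ketone, whose doubly activated C2 hydrogens allow amidine-catalysed isomerisation of the exocyclic C3=C12 bond into conjugation (the thermodynamic enone); C6 is quaternary and C7 is an ester, so no retro-Michael or retro-aldol path is open.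

**Compound list**

1 | geranyl acetate, (2E)-3,7-dimethylocta-2,6-dien-1-yl acetate | CC(=O)OC/C=C(\C)CCC=C(C)C | starting material
2 | 6,7-epoxygeranyl acetate (racemic epoxide) | CC(=O)OC/C=C(\C)CCC1OC1(C)C | intermediate
3 | (2E)-6,7-dihydroxy-3,7-dimethyloct-2-en-1-yl acetate (racemic glycol) | CC(=O)OC/C=C(\C)CCC(O)C(C)(C)O | intermediate
4 | (2E)-3-methyl-6-oxohex-2-en-1-yl acetate | CC(=O)OC/C=C(\C)CCC=O | intermediate
5 | (2E)-3-methyloct-2-ene-1,6-diol (racemic) | OC/C=C(\C)CCC(O)CC | intermediate
6 | (2E)-3-methyl-6-oxooct-2-enal | O=C/C=C(\C)CCC(=O)CC | intermediate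
7 | methyl 3-methylbut-2-enoate | COC(=O)C=C(C)C | starting material
8 | lithium 1-methoxy-3-methylbuta-1,3-dien-1-olate | [Li]OC(OC)=CC(C)=C | intermediate
9 | tert-butyl[(1-methoxy-3-methylbuta-1,3-dien-1-yl)oxy]dimethylsilane | COC(O[Si](C)(C)C(C)(C)C)=CC(C)=C | intermediate
10 | methyl (2E,5S,6E)-3,7-dimethyl-10-oxo-5-[(trichlorosilyl)oxy]dodeca-2,6-dienoate | COC(=O)/C=C(\C)C[C@H](O[Si](Cl)(Cl)Cl)/C=C(\C)CCC(=O)CC | intermediate
11 | methyl (2E,5S,6E)-5-hydroxy-3,7-dimethyl-10-oxododeca-2,6-dienoate | COC(=O)/C=C(\C)C[C@H](O)/C=C(\C)CCC(=O)CC | intermediate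
12 | methyl (2E,5S,6E)-5-[(tert-butyldimethylsilyl)oxy]-3,7-dimethyl-10-oxododeca-2,6-dienoate | COC(=O)/C=C(\C)C[C@H](O[Si](C)(C)C(C)(C)C)/C=C(\C)CCC(=O)CC | intermediate
13 | (2E,5S,6E)-5-[(tert-butyldimethylsilyl)oxy]-3,7-dimethyl-10-oxododeca-2,6-dienoic acid | OC(=O)/C=C(\C)C[C@H](O[Si](C)(C)C(C)(C)C)/C=C(\C)CCC(=O)CC | intermediate
14 | acid chloride of 13 | ClC(=O)/C=C(\C)C[C@H](O[Si](C)(C)C(C)(C)C)/C=C(\C)CCC(=O)CC | intermediate
15 | vinylketene, (5S,6E)-5-[(tert-butyldimethylsilyl)oxy]-7-methyl-3-methylidenedodeca-1,6-diene-1,10-dione | O=C=CC(=C)C[C@H](O[Si](C)(C)C(C)(C)C)/C=C(\C)CCC(=O)CC | intermediate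
16 | 4-[(tert-butyldimethylsilyl)oxy]-7-methyl-2-methylidene-7-(3-oxopentyl)bicyclo[3.1.1]heptan-6-one (silyloxy syn to the carbonyl bridge, chain anti to the three-carbon bridge) | O=C1[C@H]2[C@@H](O[Si](C)(C)C(C)(C)C)CC(=C)[C@@H]1[C@@]2(C)CCC(=O)CC | intermediate
17 | lithium 5-alkoxide of 1-[(tert-butyldimethylsilyl)oxy]-5-hydroxy-15-norlongipin-3(12)-en-7-one (C6 epimers, C6 left undefined) | CC1[C@]2(O[Li])[C@H]3[C@@H](O[Si](C)(C)C(C)(C)C)CC(=C)[C@@H]2[C@@]3(C)CCC1=O | intermediate
18 | 5-O-(methoxyoxalyl) derivative of 1-[(tert-butyldimethylsilyl)oxy]-5-hydroxy-15-norlongipin-3(12)-en-7-one (C6 epimers) | CC1[C@]2(OC(=O)C(=O)OC)[C@H]3[C@@H](O[Si](C)(C)C(C)(C)C)CC(=C)[C@@H]2[C@@]3(C)CCC1=O | intermediate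
19 | 1-[(tert-butyldimethylsilyl)oxy]-15-norlongipin-3(12)-en-7-one (C6 epimers) | CC1[C@@H]2[C@H]3[C@@H](O[Si](C)(C)C(C)(C)C)CC(=C)[C@@H]2[C@@]3(C)CCC1=O | intermediate
20 | 1-[(tert-butyldimethylsilyl)oxy]-7-[(trimethylsilyl)oxy]-15-norlongipina-3(12),6-diene | CC=1[C@@H]2[C@H]3[C@@H](O[Si](C)(C)C(C)(C)C)CC(=C)[C@@H]2[C@@]3(C)CCC=1O[Si](C)(C)C | intermediate
21 | 1-[(tert-butyldimethylsilyl)oxy]-15-hydroxylongipin-3(12)-en-7-one (C15 next to C4) | OC[C@@]1(C)[C@@H]2[C@H]3[C@@H](O[Si](C)(C)C(C)(C)C)CC(=C)[C@@H]2[C@@]3(C)CCC1=O | intermediate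
22 | 1-[(tert-butyldimethylsilyl)oxy]longipin-3(12)-ene-7,15-diol (C7–OH trans to C15) | OC[C@@]1(C)[C@@H]2[C@H]3[C@@H](O[Si](C)(C)C(C)(C)C)CC(=C)[C@@H]2[C@@]3(C)CC[C@@H]1O | intermediate
23 | 7,15-bis-angelate of 22 | C/C=C(/C)C(=O)OC[C@@]1(C)[C@@H]2[C@H]3[C@@H](O[Si](C)(C)C(C)(C)C)CC(=C)[C@@H]2[C@@]3(C)CC[C@@H]1OC(=O)/C(C)=C\C | intermediate
24 | 1-hydroxylongipin-3(12)-ene-7,15-diyl bis-angelate | C/C=C(/C)C(=O)OC[C@@]1(C)[C@@H]2[C@H]3[C@@H](O)CC(=C)[C@@H]2[C@@]3(C)CC[C@@H]1OC(=O)/C(C)=C\C | intermediate
25 | 1-oxolongipin-3(12)-ene-7,15-diyl bis-angelate (β,γ-enone) | C/C=C(/C)C(=O)OC[C@@]1(C)[C@@H]2[C@H]3C(=O)CC(=C)[C@@H]2[C@@]3(C)CC[C@@H]1OC(=O)/C(C)=C\C | intermediate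
26 | CNP0240716.1, 1-oxolongipin-2-ene-7,15-diyl bis[(2Z)-2-methylbut-2-enoate] | C/C=C(/C)C(=O)OC[C@@]1(C)[C@@H]2[C@H]3C(=O)C=C(C)[C@@H]2[C@@]3(C)CC[C@@H]1OC(=O)/C(C)=C\C | target

**Totals and risks**

Total step count: 17. Longest linear sequence: 16 steps (steps 1–4 and 6–17); step 5 is a one-step side branch.

The three steps most likely to fail:

Step 13 (facial control at C6). The two faces of the planar C6=C7 enol ether differ only through remote groups, so the ligand may discriminate poorly, and the hindered tetrasubstituted enol silane may hydrolyse faster than it adds. The fallback sets out from 20. The O–Si bond is cleaved with MeLi (THF, 0 °C) to give the regiodefined lithium enolate, monomeric formaldehyde is added at −78 °C, and both C6 epimers are accepted. Because the material is already a single enantiomer, these are diastereomers, 21 and the 6-epi ketol F1, and should separate on silica. F1 is returned to ketone 19 by base-induced retro-aldol loss of formaldehyde (K2CO3, MeOH, 40 °C) and passed through step 12 again. The route is rejoined at 21.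

Step 10 (seven-membered aldol and trapping). The aldol equilibrium may lie on the side of the open diketone, the aldolate O5 is crowded by the C1 silyloxy group, and uncyclised enolates may be acylated by the oxalyl chloride. The fallback sets out from 16 and replaces the reversible enolate aldol by an irreversible Lewis-acid one. TMSOTf/Et3N (CH2Cl2, −78 °C) gives the enol silane F2 together with its C8 regioisomer. TiCl4 (CH2Cl2, −78 °C) then drives the intramolecular Mukaiyama aldol of F2 onto the cyclobutanone and gives, after work-up, the free β-ketol F3; the C8 isomer cannot close, hydrolyses back to 16 and is recycled. F3 is acylated with ClC(O)CO2Me, DMAP and pyridine. The route is rejoined at 18.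

Step 9 (vinylketene formation and cycloaddition). The 1,4-dehydrochlorination needs high temperature, and elimination of the C1 silanolate or ketene oligomerisation may compete with the cycloaddition. The fallback sets out from 13 and makes the same ketene by an ordinary 1,2-elimination at lower temperature. LDA (3.3 equiv, THF/DMPU, −78 °C) followed by a cold AcOH quench deconjugates the acid to the deconjugated acid F4. 1-Chloro-N,N,2-trimethylprop-1-en-1-amine converts F4 into the acid chloride F5. Et3N in toluene at 60–80 °C dehydrochlorinates F5 to vinylketene 15, which cyclises as before. The route is rejoined at 16.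

Further compounds
F1 | step 13 | 6-epi ketol, 1-[(tert-butyldimethylsilyl)oxy]-15-hydroxylongipin-3(12)-en-7-one with C15 next to C11 | OC[C@]1(C)[C@@H]2[C@H]3[C@@H](O[Si](C)(C)C(C)(C)C)CC(=C)[C@@H]2[C@@]3(C)CCC1=O
F2 | step 10 | enol silane, 4-[(tert-butyldimethylsilyl)oxy]-7-methyl-2-methylidene-7-[3-(trimethylsilyloxy)pent-3-en-1-yl]bicyclo[3.1.1]heptan-6-one | O=C1[C@H]2[C@@H](O[Si](C)(C)C(C)(C)C)CC(=C)[C@@H]1[C@@]2(C)CCC(O[Si](C)(C)C)=CC
F3 | step 10 | β-ketol, 1-[(tert-butyldimethylsilyl)oxy]-5-hydroxy-15-norlongipin-3(12)-en-7-one (C6 epimers) | CC1[C@]2(O)[C@H]3[C@@H](O[Si](C)(C)C(C)(C)C)CC(=C)[C@@H]2[C@@]3(C)CCC1=O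
F4 | step 9 | deconjugated acid, (5S,6E)-5-[(tert-butyldimethylsilyl)oxy]-7-methyl-3-methylidene-10-oxododec-6-enoic acid | OC(=O)CC(=C)C[C@H](O[Si](C)(C)C(C)(C)C)/C=C(\C)CCC(=O)CC
F5 | step 9 | acid chloride of F4 | ClC(=O)CC(=C)C[C@H](O[Si](C)(C)C(C)(C)C)/C=C(\C)CCC(=O)CC
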